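The ten-membered carbocycle of the target carries an aldol-type 1,3-dioxygen pattern: C1 (free carbinol), C2 (ring methylene) and C3 (acetoxy carbon). The route disconnects C2–C3. A samarium Reformatsky macro-aldol joins a C1 bromomethyl enone to a C3 (Z)-enal, closing the ten-membered ring and setting C3 in one operation; an Evans–Tishchenko reduction with acetaldehyde then relays C3 to C1 and places the acetate on O3 directly. The precursor is a trans α-methylidene γ-lactone bearing both arms, made by zinc Barbier union of a bromobutenolide with (Z)-3-iodobut-2-enal, Mitsunobu tigloylation and Stille/NBS installation of the bromoketone.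

Key step: step 16

Remark on numbering: germacranolide numbering of the target is used for all intermediates: C1 (CHOH), C2 (ring CH2), C3 (CHOAc), C4=C5 (C4 bears C15H2OH), C6 (lactone oxygen), C7, C8 (tiglate), C9=C10 (C10 bears the C14 methyl), C11(=C13H2)–C12(=O) lactone. TBS = tert-butyldimethylsilyl, TES = triethylsilyl.

Assumption: the zinc Barbier addition of step 10 runs through the closed chair transition state usual for 3-(bromomethyl)furan-2(5H)-ones and therefore gives the C8 carbinol epimeric to the target, which step 11 inverts.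

Step 1
Reactants: 1 1,3-dihydroxyacetone (bought as its dimer); 2 ethyl (triphenylphosphoranylidene)acetate
Product: 4 4-(hydroxymethyl)furan-2(5H)-one, via dihydroxy enoate 3 (not isolated)
Conditions: CH2Cl2, rt
Reagents that add atoms: none
Why: Wittig olefination of the ketone gives an enoate in which one of the two identical CH2OH arms is necessarily cis to the ester and lactonises spontaneously, so the ring marks the future C3 (ring CH2O, cis to C6) against the future C15 (free CH2OH).

Step 2
Reactants: 4 4-(hydroxymethyl)furan-2(5H)-one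
Product: 5 4-{[(TBS)oxy]methyl}furan-2(5H)-one
Conditions: TBSCl, imidazole, DMF, 0 °C to rt
Reagents that add atoms: tert-butyldimethylsilyl chloride, CC(C)(C)[Si](C)(C)Cl
Why: Standard silylation of the primary alcohol protects O15 until the last step.

Step 3
Reactants: 5 4-{[(TBS)oxy]methyl}furan-2(5H)-one
Product: 7 (2E)-3-{[(TBS)oxy]methyl}-N-methoxy-N-methyl-4-[(TES)oxy]but-2-enamide (amide carbonyl cis to CH2OTES), via hydroxy Weinreb amide 6 (not isolated)
Conditions: MeNH(OMe)·HCl, Me3Al, CH2Cl2, 0 °C to rt; aq. potassium sodium tartrate; crude, TESCl, imidazole, CH2Cl2, 0 °C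
Reagents that add atoms: N,O-dimethylhydroxylamine hydrochloride, CNOC.Cl; triethylsilyl chloride, CC[Si](CC)(CC)Cl
Why: Weinreb aminolysis of the lactone by the aluminium amide opens the ring with the alkene geometry fixed by the former ring, and immediate silylation of the liberated C3 hydroxyl prevents relactonisation.

Step 4
Reactants: 7 Weinreb amide TES ether; 8 vinylmagnesium bromide
Product: 9 (4E)-5-{[(TBS)oxy]methyl}-6-[(TES)oxy]hexa-1,4-dien-3-one (carbonyl cis to CH2OTES)
Conditions: CH2=CHMgBr, THF, −20 to 0 °C; cold sat. aq. NH4Cl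
Reagents that add atoms: none
Why: Weinreb ketone synthesis, in which the chelated tetrahedral intermediate stops at the ketone stage, introduces C7 as a vinyl group.

Step 5
Reactants: 9 dienone
Product: 10 (3S,4E)-5-{[(TBS)oxy]methyl}-6-[(TES)oxy]hexa-1,4-dien-3-ol
Conditions: (R)-2-methyl-CBS-oxazaborolidine (0.2 equiv), catecholborane, toluene, −78 °C
Reagents that add atoms: none
Why: Corey–Bakshi–Shibata reduction, in which the β,β-disubstituted alkenyl arm acts as the large group and the vinyl group as the small one, should set C6 (S here, R after the priority change in step 7) under catalyst control.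

Step 6
Reactants: 10 (S)-dienol; 11 2-(bromomethyl)prop-2-enoic acid
Product: 12 (3S,4E)-5-{[(TBS)oxy]methyl}-6-[(TES)oxy]hexa-1,4-dien-3-yl 2-(bromomethyl)prop-2-enoate
Conditions: DCC, DMAP (5 mol%), CH2Cl2, −10 to 0 °C
Reagents that add atoms: none
Why: Steglich esterification acylates the only free hydroxyl with retention at C6, and the low temperature and small DMAP loading limit amine attack on the allylic bromide.

Step 7
Reactants: 12 dienyl 2-(bromomethyl)acrylate
Product: 13 (5R)-3-(bromomethyl)-5-[(1E)-2-{[(TBS)oxy]methyl}-3-[(TES)oxy]prop-1-en-1-yl]furan-2(5H)-one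
Conditions: second-generation Grubbs catalyst (H2IMes)(PCy3)Cl2Ru=CHPh (5 mol%), toluene (0.005 M), 80 °C
Reagents that add atoms: none
Why: Ring-closing metathesis between the monosubstituted vinyl group and the 1,1-disubstituted acrylate closes the five-membered butenolide with loss of ethene, while the trisubstituted C4=C5 alkene is too hindered to take part.

Step 8
Reactants: 14 but-2-yn-1-ol
Product: 16 (2Z)-3-iodobut-2-en-1-ol, via cyclic vinylalanate 15 (not isolated)
Conditions: NaAlH2(OCH2CH2OMe)2, THF, 0 °C to rt; then I2, THF, −78 °C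
Reagents that add atoms: iodine, II
Why: Hydroxyl-directed trans-hydroalumination places aluminium on the distal alkyne carbon and iodinolysis with retention gives the iodoalkene in which iodine (the future C1) is cis to the CH2OH carbon (the future C8).

Step 9
Reactants: 16 (2Z)-3-iodobut-2-en-1-ol
Product: 17 (2Z)-3-iodobut-2-enal
Conditions: MnO2, CH2Cl2, rt
Reagents that add atoms: none
Why: Heterogeneous allylic oxidation under neutral conditions gives the enal without Z/E isomerisation.

Step 10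
Reactants: 13 bromobutenolide; 17 (2Z)-3-iodobut-2-enal
Product: 19 (4R,5R)-4-[(1R,2Z)-1-hydroxy-3-iodobut-2-en-1-yl]-3-methylidene-5-[(1E)-2-{[(TBS)oxy]methyl}-3-[(TES)oxy]prop-1-en-1-yl]oxolan-2-one (C6 and C7 as in the target; C8 epimeric), via allylzinc bromide 18 (not isolated)
Conditions: Zn dust, THF/sat. aq. NH4Cl (2:1), 0 °C to rt
Reagents that add atoms: none
Why: Zinc Barbier allylation, in which the allylzinc adds through C7 in a six-membered chair on the butenolide face anti to the C6 substituent (trans lactone, C7 set) with the aldehyde substituent equatorial (C8 set, epimeric to the target), regenerates the α-methylidene lactone in the same event.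

Step 11
Reactants: 19 allylic alcohol; 20 tiglic acid
Product: 21 (1S,2Z)-3-iodo-1-{(2R,3S)-2-[(1E)-2-{[(TBS)oxy]methyl}-3-[(TES)oxy]prop-1-en-1-yl]-4-methylidene-5-oxooxolan-3-yl}but-2-en-1-yl (2E)-2-methylbut-2-enoate
Conditions: PPh3, DIAD, toluene, 0 °C to rt
Reagents that add atoms: none
Why: Mitsunobu esterification displaces the C8 oxyphosphonium by tiglate in an SN2 sense, which inverts C8 to the natural configuration and installs the ester at once, the SN2′ path being blocked by the fully substituted iodine-bearing C10.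

Step 12
Reactants: 21 iodo tiglate; 22 tributyl(1-ethoxyvinyl)stannane
Product: 23 (1R,2Z)-4-ethoxy-3-methyl-1-{(2R,3S)-2-[(1E)-2-{[(TBS)oxy]methyl}-3-[(TES)oxy]prop-1-en-1-yl]-4-methylidene-5-oxooxolan-3-yl}penta-2,4-dien-1-yl (2E)-2-methylbut-2-enoate
Conditions: Pd2(dba)3 (2.5 mol%), AsPh3 (20 mol%), CuI (10 mol%), DMF, 40 °C
Reagents that add atoms: none
Why: Stille coupling with retention of the alkene geometry brings in C1 and C2 as a masked acetyl group, and the fast ligand- and copper-accelerated transmetalation should outrun Heck insertion into the methylidene lactone.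

Step 13
Reactants: 23 ethoxydiene
Product: 24 (1R,2Z)-5-bromo-3-methyl-4-oxo-1-{(2R,3S)-2-[(1E)-2-{[(TBS)oxy]methyl}-3-[(TES)oxy]prop-1-en-1-yl]-4-methylidene-5-oxooxolan-3-yl}pent-2-en-1-yl (2E)-2-methylbut-2-enoate
Conditions: NBS, THF/H2O (4:1), 0 °C
Reagents that add atoms: N-bromosuccinimide, O=C1CCC(=O)N1Br; water, O
Why: The enol ether is by far the most electron-rich alkene, so it is brominated at C2 and the oxocarbenium ion is hydrolysed to the bromomethyl ketone.

Step 14
Reactants: 24 bromoketone TES ether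
Product: 25 (1R,2Z)-5-bromo-1-{(2R,3S)-2-[(1E)-2-{[(TBS)oxy]methyl}-3-hydroxyprop-1-en-1-yl]-4-methylidene-5-oxooxolan-3-yl}-3-methyl-4-oxopent-2-en-1-yl (2E)-2-methylbut-2-enoate
Conditions: PPTS (0.2 equiv), MeOH/CH2Cl2 (1:1), 0 °C
Reagents that add atoms: none
Why: A primary TES ether is solvolysed under mild acid far faster than the primary TBS ether, which frees only the C3 hydroxyl.

Step 15
Reactants: 25 allylic alcohol
Product: 26 (1R,2Z)-5-bromo-1-{(2R,3S)-2-[(1Z)-2-{[(TBS)oxy]methyl}-3-oxoprop-1-en-1-yl]-4-methylidene-5-oxooxolan-3-yl}-3-methyl-4-oxopent-2-en-1-yl (2E)-2-methylbut-2-enoate (CHO cis to C6)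
Conditions: Dess–Martin periodinane, NaHCO3, CH2Cl2, 0 °C
Reagents that add atoms: none
Why: Buffered Dess–Martin oxidation converts the primary allylic alcohol into the enal without isomerising the C4=C5 alkene and without touching the bromoketone.

Step 16
Reactants: 26 bromoketone enal
Product: 28 (3S,6R,7S,8R)-15-[(TBS)oxy]-3-hydroxy-1-oxogermacra-4Z,9Z,11(13)-trien-6,12-olid-8-yl (2E)-2-methylbut-2-enoate, via samarium dienolate 27 (not isolated)
Conditions: SmI2 (2.2 equiv, 0.1 M in THF) added dropwise to 26 (0.002 M in THF), −78 °C; sat. aq. NH4Cl at −78 °C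
Reagents that add atoms: none
Why: Divalent samarium reduces the C2–Br bond by two single-electron transfers much faster than it attacks the enal, the methylidene lactone or the acyloxy enone, and the trivalent samarium dienolate 27 adds through C2 to the C3 aldehyde in a chelated Zimmerman–Traxler-type aldol, that is an intramolecular samarium Reformatsky reaction, a reaction type established for closing medium and large rings. The ten-membered carbocycle closes in a 10-(enolendo)-exo-trig mode, and the two cis double bonds and the trans lactone pre-fold the chain into the low-strain cis,cis-cyclodeca-1,6-diene framework. The new stereocentre C3 is controlled by C6 and C7 through that framework: the enal reacts s-trans (the s-cis rotamer would press the carbonyl oxygen against C6 by 1,3-allylic strain), and in the chair-like transition state C2 approaches the aldehyde face opposite to the one on which the lactone holds C7, which places the new hydroxyl pseudo-equatorial and should give (3S). The boat-like alternative leading to (3R) brings the C2 methylene against the inward-pointing H7 across the ring. The step needs chemoselectivity for the C–Br bond and cyclisation over oligomerisation, which the inverse addition at −78 °C (the reductant is never in excess) and the high dilution secure. The cold buffered quench protects the β-hydroxy ketone from retro-aldol cleavage and dehydration.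

Step 17
Reactants: 28 macrocyclic β-hydroxy ketone; 29 acetaldehyde
Product: 30 (1S,3S,6R,7R,8R)-3-acetoxy-15-[(TBS)oxy]-1-hydroxygermacra-4Z,9Z,11(13)-trien-6,12-olid-8-yl (2E)-2-methylbut-2-enoate
Conditions: MeCHO (10 equiv), SmI2 (0.3 equiv, premixed with the aldehyde), THF, −10 °C
Reagents that add atoms: none
Why: In this Evans–Tishchenko reduction the C3 hydroxyl adds to acetaldehyde and the trivalent samarium catalyst holds the hemiacetal and the C1 ketone in a six-membered chair from which hydride is delivered intramolecularly to C1, which gives the 1,3-anti carbinol (1S) and leaves the acetate on O3.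

Step 18
Reactants: 30 15-O-TBS derivative of the target
Product: 31 (1S,3S,6R,7R,8R)-3-acetoxy-1,15-dihydroxy-8-[(2E)-2-methylbut-2-enoyloxy]germacra-4Z,9Z,11(13)-trien-6,12-olide
Conditions: HF·pyridine, pyridine, THF, 0 °C
Reagents that add atoms: none
Why: Buffered HF·pyridine cleaves the primary allylic TBS ether under non-basic conditions, so the C3 acetate should not migrate and the methylidene lactone and tiglate stay intact.

Compound list
1 | 1,3-dihydroxyacetone (bought as its dimer) | OCC(=O)CO | starting material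
2 | ethyl (triphenylphosphoranylidene)acetate | CCOC(=O)C=P(c1ccccc1)(c1ccccc1)c1ccccc1 | starting material
3 | ethyl 4-hydroxy-3-(hydroxymethyl)but-2-enoate (not isolated) | CCOC(=O)C=C(CO)CO | intermediate
4 | 4-(hydroxymethyl)furan-2(5H)-one | O=C1C=C(CO)CO1 | intermediate
5 | 4-{[(TBS)oxy]methyl}furan-2(5H)-one | O=C1C=C(CO[Si](C)(C)C(C)(C)C)CO1 | intermediate
6 | (2E)-3-{[(TBS)oxy]methyl}-4-hydroxy-N-methoxy-N-methylbut-2-enamide, amide carbonyl cis to CH2OH (not isolated) | CON(C)C(=O)/C=C(/CO[Si](C)(C)C(C)(C)C)CO | intermediate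
7 | (2E)-3-{[(TBS)oxy]methyl}-N-methoxy-N-methyl-4-[(TES)oxy]but-2-enamide, amide carbonyl cis to CH2OTES | CON(C)C(=O)/C=C(/CO[Si](C)(C)C(C)(C)C)CO[Si](CC)(CC)CC | intermediate
8 | vinylmagnesium bromide | C=C[Mg]Br | starting material
9 | (4E)-5-{[(TBS)oxy]methyl}-6-[(TES)oxy]hexa-1,4-dien-3-one, carbonyl cis to CH2OTES | C=CC(=O)/C=C(/CO[Si](C)(C)C(C)(C)C)CO[Si](CC)(CC)CC | intermediate
10 | (3S,4E)-5-{[(TBS)oxy]methyl}-6-[(TES)oxy]hexa-1,4-dien-3-ol | C=C[C@H](O)/C=C(/CO[Si](C)(C)C(C)(C)C)CO[Si](CC)(CC)CC | intermediate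
11 | 2-(bromomethyl)prop-2-enoic acid | C=C(CBr)C(=O)O | starting material
12 | (3S,4E)-5-{[(TBS)oxy]methyl}-6-[(TES)oxy]hexa-1,4-dien-3-yl 2-(bromomethyl)prop-2-enoate | C=C(CBr)C(=O)O[C@@H](C=C)/C=C(/CO[Si](C)(C)C(C)(C)C)CO[Si](CC)(CC)CC | intermediate
13 | (5R)-3-(bromomethyl)-5-[(1E)-2-{[(TBS)oxy]methyl}-3-[(TES)oxy]prop-1-en-1-yl]furan-2(5H)-one | O=C1O[C@H](/C=C(/CO[Si](C)(C)C(C)(C)C)CO[Si](CC)(CC)CC)C=C1CBr | intermediate
14 | but-2-yn-1-ol | CC#CCO | starting material
15 | sodium 2,2-bis(2-methoxyethoxy)-3-methyl-2,5-dihydro-1,2-oxaaluminol-2-uide, the cyclic vinylalanate (not isolated) | [Na+].CC1=CCO[Al-]1(OCCOC)OCCOC | intermediate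
16 | (2Z)-3-iodobut-2-en-1-ol | C/C(I)=C/CO | intermediate
17 | (2Z)-3-iodobut-2-enal | C/C(I)=C/C=O | intermediate
18 | allylzinc bromide of 13, {[(5R)-2-oxo-5-(alkenyl)-2,5-dihydrofuran-3-yl]methyl}zinc bromide (not isolated) | O=C1O[C@H](/C=C(/CO[Si](C)(C)C(C)(C)C)CO[Si](CC)(CC)CC)C=C1C[Zn]Br | intermediate
19 | (4R,5R)-4-[(1R,2Z)-1-hydroxy-3-iodobut-2-en-1-yl]-3-methylidene-5-[(1E)-2-{[(TBS)oxy]methyl}-3-[(TES)oxy]prop-1-en-1-yl]oxolan-2-one (C8 epimeric to the target) | C=C1C(=O)O[C@H](/C=C(/CO[Si](C)(C)C(C)(C)C)CO[Si](CC)(CC)CC)[C@H]1[C@@H](O)/C=C(C)\I | intermediate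
20 | tiglic acid, (2E)-2-methylbut-2-enoic acid | C/C=C(\C)C(=O)O | starting material
21 | (1S,2Z)-3-iodo-1-{(2R,3S)-2-[(1E)-2-{[(TBS)oxy]methyl}-3-[(TES)oxy]prop-1-en-1-yl]-4-methylidene-5-oxooxolan-3-yl}but-2-en-1-yl (2E)-2-methylbut-2-enoate | C=C1C(=O)O[C@H](/C=C(/CO[Si](C)(C)C(C)(C)C)CO[Si](CC)(CC)CC)[C@H]1[C@H](OC(=O)/C(C)=C/C)/C=C(C)\I | intermediate
22 | tributyl(1-ethoxyvinyl)stannane | CCOC(=C)[Sn](CCCC)(CCCC)CCCC | starting material
23 | (1R,2Z)-4-ethoxy-3-methyl-1-{(2R,3S)-2-[(1E)-2-{[(TBS)oxy]methyl}-3-[(TES)oxy]prop-1-en-1-yl]-4-methylidene-5-oxooxolan-3-yl}penta-2,4-dien-1-yl (2E)-2-methylbut-2-enoate | C=C1C(=O)O[C@H](/C=C(/CO[Si](C)(C)C(C)(C)C)CO[Si](CC)(CC)CC)[C@H]1[C@H](OC(=O)/C(C)=C/C)/C=C(C)\C(=C)OCC | intermediate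
24 | (1R,2Z)-5-bromo-3-methyl-4-oxo-1-{(2R,3S)-2-[(1E)-2-{[(TBS)oxy]methyl}-3-[(TES)oxy]prop-1-en-1-yl]-4-methylidene-5-oxooxolan-3-yl}pent-2-en-1-yl (2E)-2-methylbut-2-enoate | C=C1C(=O)O[C@H](/C=C(/CO[Si](C)(C)C(C)(C)C)CO[Si](CC)(CC)CC)[C@H]1[C@H](OC(=O)/C(C)=C/C)/C=C(C)\C(=O)CBr | intermediate
25 | (1R,2Z)-5-bromo-1-{(2R,3S)-2-[(1E)-2-{[(TBS)oxy]methyl}-3-hydroxyprop-1-en-1-yl]-4-methylidene-5-oxooxolan-3-yl}-3-methyl-4-oxopent-2-en-1-yl (2E)-2-methylbut-2-enoate | C=C1C(=O)O[C@H](/C=C(/CO[Si](C)(C)C(C)(C)C)CO)[C@H]1[C@H](OC(=O)/C(C)=C/C)/C=C(C)\C(=O)CBr | intermediate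
26 | (1R,2Z)-5-bromo-1-{(2R,3S)-2-[(1Z)-2-{[(TBS)oxy]methyl}-3-oxoprop-1-en-1-yl]-4-methylidene-5-oxooxolan-3-yl}-3-methyl-4-oxopent-2-en-1-yl (2E)-2-methylbut-2-enoate | C=C1C(=O)O[C@H](/C=C(/CO[Si](C)(C)C(C)(C)C)C=O)[C@H]1[C@H](OC(=O)/C(C)=C/C)/C=C(C)\C(=O)CBr | intermediate
27 | diiodosamarium dienolate of 26, O–SmI2 on C1 and C1=C2 double bond (not isolated) | C=C1C(=O)O[C@H](/C=C(/CO[Si](C)(C)C(C)(C)C)C=O)[C@H]1[C@H](OC(=O)/C(C)=C/C)/C=C(C)\C(=C)O[Sm](I)I | intermediate
28 | (3S,6R,7S,8R)-15-[(TBS)oxy]-3-hydroxy-1-oxogermacra-4Z,9Z,11(13)-trien-6,12-olid-8-yl (2E)-2-methylbut-2-enoate | C=C1C(=O)O[C@@H]2/C=C(/CO[Si](C)(C)C(C)(C)C)[C@@H](O)CC(=O)/C(C)=C\[C@@H](OC(=O)/C(C)=C/C)[C@@H]12 | intermediate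
29 | acetaldehyde | CC=O | starting material
30 | (1S,3S,6R,7R,8R)-3-acetoxy-15-[(TBS)oxy]-1-hydroxygermacra-4Z,9Z,11(13)-trien-6,12-olid-8-yl (2E)-2-methylbut-2-enoate | C=C1C(=O)O[C@@H]2/C=C(/CO[Si](C)(C)C(C)(C)C)[C@@H](OC(C)=O)C[C@H](O)/C(C)=C\[C@@H](OC(=O)/C(C)=C/C)[C@@H]12 | intermediate
31 | (1S,3S,6R,7R,8R)-3-acetoxy-1,15-dihydroxy-8-[(2E)-2-methylbut-2-enoyloxy]germacra-4Z,9Z,11(13)-trien-6,12-olide | C=C1C(=O)O[C@@H]2/C=C(/CO)[C@@H](OC(C)=O)C[C@H](O)/C(C)=C\[C@@H](OC(=O)/C(C)=C/C)[C@@H]12 | target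

Total step count: 18. Longest linear sequence: 16 steps (steps 1 to 7 and 10 to 18, from 1,3-dihydroxyacetone).

Steps most likely to fail

Step 16. The ring closure may show poor facial selectivity at C3 if a boat-like or s-cis transition state competes, and single-electron reduction of the enal may divert material. The fallback sets out from 23 and replaces the reductive, substrate-controlled aldol by a non-reductive, reagent-controlled one. Aqueous acetic acid in THF at 0 °C hydrolyses both the enol ether and the TES ether of 23 to the hydroxy methyl ketone F1. Dess–Martin oxidation then gives the keto enal F2. A diisopinocampheylboron chloride/Et3N aldol at high dilution in Et2O, with the Ipc2BCl antipode that directs the methyl ketone enol borinate to the si face of the C3 aldehyde and with a non-oxidative work-up, closes the same C2–C3 bond and comes back to the route at 28.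

Step 11. The activated C8 oxyphosphonium may undergo elimination toward the cross-conjugated triene, or inversion may be incomplete at this hindered centre. The fallback sets out from 13 and forms the natural C8 carbinol directly, so no inversion is needed. Exchange of the bromide with (Bu3Sn)2 under Pd(PPh3)4 catalysis gives the allylstannane F3. Its BF3·OEt2-promoted addition to 17 at −78 °C runs through an open antiperiplanar transition state, which should give the C8 epimer of 19, the natural carbinol F4. Yamaguchi esterification of F4 with 20 (retention) comes back to the route at 21.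

Step 5. Enantioface discrimination may be insufficient because both ketone substituents are alkenyl groups. The fallback sets out from 9: Luche reduction (NaBH4, CeCl3·7H2O, MeOH) gives the racemic dienol F5. Kinetic resolution with Candida antarctica lipase B and vinyl acetate acylates the R enantiomer to the acetate F6 and leaves the S alcohol, which is 10.

Further compounds
F1 | step 16 | (1R,2Z)-1-{(2R,3S)-2-[(1E)-2-{[(TBS)oxy]methyl}-3-hydroxyprop-1-en-1-yl]-4-methylidene-5-oxooxolan-3-yl}-3-methyl-4-oxopent-2-en-1-yl (2E)-2-methylbut-2-enoate | C=C1C(=O)O[C@H](/C=C(/CO[Si](C)(C)C(C)(C)C)CO)[C@H]1[C@H](OC(=O)/C(C)=C/C)/C=C(C)\C(C)=O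
F2 | step 16 | (1R,2Z)-1-{(2R,3S)-2-[(1Z)-2-{[(TBS)oxy]methyl}-3-oxoprop-1-en-1-yl]-4-methylidene-5-oxooxolan-3-yl}-3-methyl-4-oxopent-2-en-1-yl (2E)-2-methylbut-2-enoate | C=C1C(=O)O[C@H](/C=C(/CO[Si](C)(C)C(C)(C)C)C=O)[C@H]1[C@H](OC(=O)/C(C)=C/C)/C=C(C)\C(C)=O
F3 | step 11 | (5R)-5-[(1E)-2-{[(TBS)oxy]methyl}-3-[(TES)oxy]prop-1-en-1-yl]-3-[(tributylstannyl)methyl]furan-2(5H)-one | O=C1O[C@H](/C=C(/CO[Si](C)(C)C(C)(C)C)CO[Si](CC)(CC)CC)C=C1C[Sn](CCCC)(CCCC)CCCC
F4 | step 11 | (4R,5R)-4-[(1S,2Z)-1-hydroxy-3-iodobut-2-en-1-yl]-3-methylidene-5-[(1E)-2-{[(TBS)oxy]methyl}-3-[(TES)oxy]prop-1-en-1-yl]oxolan-2-one | C=C1C(=O)O[C@H](/C=C(/CO[Si](C)(C)C(C)(C)C)CO[Si](CC)(CC)CC)[C@H]1[C@H](O)/C=C(C)\I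
F5 | step 5 | racemic (4E)-5-{[(TBS)oxy]methyl}-6-[(TES)oxy]hexa-1,4-dien-3-ol | C=CC(O)/C=C(/CO[Si](C)(C)C(C)(C)C)CO[Si](CC)(CC)CC
F6 | step 5 | (3R,4E)-5-{[(TBS)oxy]methyl}-6-[(TES)oxy]hexa-1,4-dien-3-yl acetate | C=C[C@@H](OC(C)=O)/C=C(/CO[Si](C)(C)C(C)(C)C)CO[Si](CC)(CC)CC
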